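Ring B of the tetralin is cut at C3–C4 and C1–C8a (tetralin numbering, C1 = aryl-bearing carbon). This is a [3+3] union of a syringyl benzyl bromide (C4, C4a, C8a) with a C1–C2–C3 unit held in a γ-butyrolactone (C9 carbonyl on C3, C9' on C2). The key step exploits three features: C3 is α to C9 (enolate), C1 is a para-oxygenated benzylic carbon of the guaiacyl ring (ionizable), and C8a lies para to the C6 methoxy group. In one flask the lactone enolate is benzylated trans, then acid triggers a hydroxymatairesinol-to-conidendrin-type Friedel–Crafts closure. The precursor is an Evans-aldol-derived β-[aryl(silyloxy)methyl]butyrolactone; lactone reduction and debenzylation finish.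

Key step: step 7

Assumption: the oxazolidinone, the acid chloride, the aldehyde and 4-hydroxy-3,5-dimethoxybenzyl alcohol are taken as commercial.

Step 1
Reactants: 1 (S)-4-benzyl-2-oxazolidinone; 2 methyl 4-chloro-4-oxobutanoate
Product: 3 methyl 4-[(4S)-4-benzyl-2-oxo-1,3-oxazolidin-3-yl]-4-oxobutanoate
Conditions: n-BuLi, THF, −78 °C; then 2, −78 → 0 °C
Reagents that add atoms: none
Why: N-acylation of the lithiated oxazolidinone at the acid chloride carbonyl, which reacts far faster than the methyl ester at low temperature; no stereocentre is formed.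

Step 2
Reactants: 3 methyl 4-[(4S)-4-benzyl-2-oxo-1,3-oxazolidin-3-yl]-4-oxobutanoate; 4 4-(benzyloxy)-3-methoxybenzaldehyde
Product: 5 methyl (3S,4S)-3-[(4S)-4-benzyl-2-oxo-1,3-oxazolidine-3-carbonyl]-4-[4-(benzyloxy)-3-methoxyphenyl]-4-hydroxybutanoate
Conditions: Bu2BOTf, iPr2NEt, CH2Cl2, 0 °C; 4, −78 → 0 °C; then pH 7 buffer, MeOH, 30% H2O2, 0 °C
Reagents that add atoms: none
Why: Evans syn-aldol reaction, in which the Z-boron enolate of the imide (the ester α-position is not enolized) adds to the aldehyde through a closed chair transition state on the face opposite the benzyl group of the (S)-auxiliary, setting the α-carbon (future C2) as (S) and the carbinol syn to it; only the former centre is needed later.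

Step 3
Reactants: 5 methyl (3S,4S)-3-[(4S)-4-benzyl-2-oxo-1,3-oxazolidine-3-carbonyl]-4-[4-(benzyloxy)-3-methoxyphenyl]-4-hydroxybutanoate
Product: 6 methyl (3S,4S)-3-[(4S)-4-benzyl-2-oxo-1,3-oxazolidine-3-carbonyl]-4-[4-(benzyloxy)-3-methoxyphenyl]-4-[(tert-butyldimethylsilyl)oxy]butanoate
Conditions: TBSOTf, 2,6-lutidine, CH2Cl2, −78 → 0 °C (crude 5 used directly)
Reagents that add atoms: tert-butyldimethylsilyl triflate (TBSOTf), CC(C)(C)[Si](C)(C)OS(=O)(=O)C(F)(F)F
Why: Silylation of the hindered benzylic alcohol with a silyl triflate and a non-nucleophilic base blocks lactonization of this oxygen onto the ester and installs the later leaving group at C1, with no stereocentre touched.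

Step 4
Reactants: 6 methyl (3S,4S)-3-[(4S)-4-benzyl-2-oxo-1,3-oxazolidine-3-carbonyl]-4-[4-(benzyloxy)-3-methoxyphenyl]-4-[(tert-butyldimethylsilyl)oxy]butanoate
Product: 8 (4R)-4-{(S)-[4-(benzyloxy)-3-methoxyphenyl][(tert-butyldimethylsilyl)oxy]methyl}oxolan-2-one, via hydroxy ester 7 (not isolated)
Conditions: NaBH4, THF/H2O (4:1), 0 °C → rt
Reagents that add atoms: none
Why: Reductive cleavage of the N-acyloxazolidinone, in which NaBH4 attacks the activated exocyclic imide carbonyl in preference to the methyl ester and the primary alcohol so formed closes onto the ester (5-exo-trig lactonization), so that C9' carries the ring oxygen and C9 the carbonyl while the C2 stereocentre is untouched.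

Step 5
Reactants: 9 4-hydroxy-3,5-dimethoxybenzyl alcohol
Product: 10 [4-(benzyloxy)-3,5-dimethoxyphenyl]methanol
Conditions: BnBr, K2CO3, acetone, reflux
Reagents that add atoms: benzyl bromide, BrCc1ccccc1
Why: Williamson etherification, in which K2CO3 deprotonates only the phenol, so O-benzylation is chemoselective over the benzylic alcohol.

Step 6
Reactants: 10 [4-(benzyloxy)-3,5-dimethoxyphenyl]methanol
Product: 11 2-(benzyloxy)-5-(bromomethyl)-1,3-dimethoxybenzene
Conditions: PBr3, Et2O, 0 °C; used at once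
Reagents that add atoms: phosphorus tribromide, BrP(Br)Br
Why: Bromination of the electron-rich benzylic alcohol through its phosphite ester (SN2 by bromide); the labile bromide is not stored.

Step 7
Reactants: 8 (4R)-4-{(S)-[4-(benzyloxy)-3-methoxyphenyl][(tert-butyldimethylsilyl)oxy]methyl}oxolan-2-one; 11 2-(benzyloxy)-5-(bromomethyl)-1,3-dimethoxybenzene
Product: 13 (3aR,4S,9aR)-6-(benzyloxy)-4-[4-(benzyloxy)-3-methoxyphenyl]-5,7-dimethoxy-3a,4,9,9a-tetrahydronaphtho[2,3-c]furan-1(3H)-one, via trans-benzylated lactone 12 (not isolated)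
Conditions: LiN(SiMe3)2, THF, −78 °C; 11, DMPU, −78 → −30 °C; then solvent exchanged for CH2Cl2 without work-up, TFA, 0 °C → rt
Reagents that add atoms: none
Why: Deprotonation of 8 gives the lithium enolate at C3, which displaces bromide from 11 (SN2) on the face anti to the bulky C2 side chain and so should set C3 (R) in trans-lactone 12 (bond C3–C4). After the switch to TFA/CH2Cl2 the para-benzyloxybenzylic silyl ether ionizes to the C1 cation (an O-alkylated para-quinone methide), which the pendant ring attacks at C8a in an intramolecular Friedel–Crafts alkylation (bond C1–C8a). The closest known reactions are the trans-selective α-benzylation of β-substituted γ-butyrolactone enolates and the acid-mediated cyclization of hydroxymatairesinol to α-conidendrin. Ring B closes as a six-membered ring by cation–arene attack (6-endo with respect to the arene π bond), and the lactone becomes trans-fused. C1 should be set (S) under control of C2: in the chair-like transition state the guaiacyl group lies pseudo-equatorial, trans to the C2–C9' bond, so the carbinol configuration of 8 is irrelevant. The step needs trans selectivity in the benzylation (secured by the C2 substituent), mono-C-alkylation (lithium enolate at −78 °C, one equivalent of base) and no regiochemical choice in the arene, whose two free ortho positions are equivalent and each para to a methoxy group.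

Step 8
Reactants: 13 (3aR,4S,9aR)-6-(benzyloxy)-4-[4-(benzyloxy)-3-methoxyphenyl]-5,7-dimethoxy-3a,4,9,9a-tetrahydronaphtho[2,3-c]furan-1(3H)-one
Product: 14 [(1S,2R,3R)-7-(benzyloxy)-1-[4-(benzyloxy)-3-methoxyphenyl]-6,8-dimethoxy-1,2,3,4-tetrahydronaphthalene-2,3-diyl]dimethanol
Conditions: LiAlH4, THF, 0 °C → rt
Reagents that add atoms: none
Why: Hydride reduction of the γ-lactone to the 1,4-diol (the α-conidendrin-to-isolariciresinol type reduction) delivers both hydroxymethyl groups at once, reduction being faster than enolization so that C3 keeps its configuration.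

Step 9
Reactants: 14 [(1S,2R,3R)-7-(benzyloxy)-1-[4-(benzyloxy)-3-methoxyphenyl]-6,8-dimethoxy-1,2,3,4-tetrahydronaphthalene-2,3-diyl]dimethanol
Product: 15 (+)-8-methoxyisolariciresinol, (1S,2R,3R)-1-(4-hydroxy-3-methoxyphenyl)-2,3-bis(hydroxymethyl)-6,8-dimethoxy-1,2,3,4-tetrahydronaphthalen-7-ol
Conditions: H2 (1 atm), 10% Pd on carbon, EtOAc/MeOH, rt
Reagents that add atoms: none
Why: Hydrogenolysis of the two aryl benzyl ethers over Pd on carbon, under which the methyl ethers, the alcohols and the doubly benzylic C1–H bond should be inert.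

Compound list
1 | (S)-4-benzyl-2-oxazolidinone | O=C1OC[C@H](Cc2ccccc2)N1 | starting material
2 | methyl 4-chloro-4-oxobutanoate | COC(=O)CCC(Cl)=O | starting material
3 | methyl 4-[(4S)-4-benzyl-2-oxo-1,3-oxazolidin-3-yl]-4-oxobutanoate | COC(=O)CCC(=O)N1[C@@H](Cc2ccccc2)COC1=O | intermediate
4 | 4-(benzyloxy)-3-methoxybenzaldehyde | COc1cc(C=O)ccc1OCc1ccccc1 | starting material
5 | methyl (3S,4S)-3-[(4S)-4-benzyl-2-oxo-1,3-oxazolidine-3-carbonyl]-4-[4-(benzyloxy)-3-methoxyphenyl]-4-hydroxybutanoate | COC(=O)C[C@H](C(=O)N1[C@@H](Cc2ccccc2)COC1=O)[C@H](O)c1ccc(OCc2ccccc2)c(OC)c1 | intermediate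
6 | methyl (3S,4S)-3-[(4S)-4-benzyl-2-oxo-1,3-oxazolidine-3-carbonyl]-4-[4-(benzyloxy)-3-methoxyphenyl]-4-[(tert-butyldimethylsilyl)oxy]butanoate | COC(=O)C[C@H](C(=O)N1[C@@H](Cc2ccccc2)COC1=O)[C@H](O[Si](C)(C)C(C)(C)C)c1ccc(OCc2ccccc2)c(OC)c1 | intermediate
7 | methyl (3R,4S)-4-[4-(benzyloxy)-3-methoxyphenyl]-4-[(tert-butyldimethylsilyl)oxy]-3-(hydroxymethyl)butanoate (hydroxy ester, not isolated) | COC(=O)C[C@H](CO)[C@H](O[Si](C)(C)C(C)(C)C)c1ccc(OCc2ccccc2)c(OC)c1 | intermediate
8 | (4R)-4-{(S)-[4-(benzyloxy)-3-methoxyphenyl][(tert-butyldimethylsilyl)oxy]methyl}oxolan-2-one | O=C1OC[C@@H](C1)[C@H](O[Si](C)(C)C(C)(C)C)c1ccc(OCc2ccccc2)c(OC)c1 | intermediate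
9 | 4-hydroxy-3,5-dimethoxybenzyl alcohol | COc1cc(CO)cc(OC)c1O | starting material
10 | [4-(benzyloxy)-3,5-dimethoxyphenyl]methanol | COc1cc(CO)cc(OC)c1OCc1ccccc1 | intermediate
11 | 2-(benzyloxy)-5-(bromomethyl)-1,3-dimethoxybenzene | COc1cc(CBr)cc(OC)c1OCc1ccccc1 | intermediate
12 | (3R,4R)-3-[4-(benzyloxy)-3,5-dimethoxybenzyl]-4-{(S)-[4-(benzyloxy)-3-methoxyphenyl][(tert-butyldimethylsilyl)oxy]methyl}oxolan-2-one (trans-benzylated lactone, not isolated) | COc1cc(C[C@H]2C(=O)OC[C@@H]2[C@H](O[Si](C)(C)C(C)(C)C)c2ccc(OCc3ccccc3)c(OC)c2)cc(OC)c1OCc1ccccc1 | intermediate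
13 | (3aR,4S,9aR)-6-(benzyloxy)-4-[4-(benzyloxy)-3-methoxyphenyl]-5,7-dimethoxy-3a,4,9,9a-tetrahydronaphtho[2,3-c]furan-1(3H)-one | COc1cc([C@H]2c3c(cc(OC)c(OCc4ccccc4)c3OC)C[C@H]5C(=O)OC[C@H]25)ccc1OCc1ccccc1 | intermediate
14 | [(1S,2R,3R)-7-(benzyloxy)-1-[4-(benzyloxy)-3-methoxyphenyl]-6,8-dimethoxy-1,2,3,4-tetrahydronaphthalene-2,3-diyl]dimethanol | COc1cc([C@H]2c3c(cc(OC)c(OCc4ccccc4)c3OC)C[C@@H](CO)[C@@H]2CO)ccc1OCc1ccccc1 | intermediate
15 | (+)-8-methoxyisolariciresinol, (1S,2R,3R)-1-(4-hydroxy-3-methoxyphenyl)-2,3-bis(hydroxymethyl)-6,8-dimethoxy-1,2,3,4-tetrahydronaphthalen-7-ol | COc1cc([C@H]2c3c(cc(OC)c(O)c3OC)C[C@@H](CO)[C@@H]2CO)ccc1O | target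

Total step count: 9. Longest linear sequence: 7 (steps 1, 2, 3, 4, 7, 8, 9).

Steps most likely to fail

Step 7 (key step). The acid stage may not follow cleanly in the same flask: lithium and amine salts and residual THF can buffer the acid so that the silyl ether ionizes slowly. The C1 cation may be lost by elimination toward C2 or by capture by trifluoroacetate, the aryl benzyl ethers may be partly cleaved, and the benzylation may be less than fully trans-selective. The fallback takes the annulation apart into isolated operations with a different cation precursor. It sets out from 8, which is benzylated with 11 as in the route, but lactone 12 is now isolated and purified. HF·pyridine in THF removes the silyl group to give the carbinol (3R,4R)-3-[4-(benzyloxy)-3,5-dimethoxybenzyl]-4-{(S)-[4-(benzyloxy)-3-methoxyphenyl](hydroxy)methyl}oxolan-2-one F1. F1 is cyclized with BF3·OEt2 in CH2Cl2 at −20 → 0 °C, the established conditions for hydroxymatairesinol-type carbinols, and the sequence comes back to the route at 13.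

Step 2. The aldol hydroxyl may lactonize onto the methyl ester during work-up, placing the ring oxygen on the benzylic carbon, or the adduct may revert by retro-aldol cleavage before silylation. The fallback redesigns the succinate arm so that ring closure is decoupled from the aldol. It sets out from 1, which is acylated with the mixed anhydride 4-tert-butoxy-4-oxobutanoic pivalic anhydride F2 (from commercial 4-tert-butoxy-4-oxobutanoic acid, PivCl, Et3N, THF, −20 °C; then 1, LiCl) to give tert-butyl 4-[(4S)-4-benzyl-2-oxo-1,3-oxazolidin-3-yl]-4-oxobutanoate F3. The same boron aldol with 4 gives tert-butyl (3S,4S)-3-[(4S)-4-benzyl-2-oxo-1,3-oxazolidine-3-carbonyl]-4-[4-(benzyloxy)-3-methoxyphenyl]-4-hydroxybutanoate F4, whose tert-butyl ester should resist lactonization. TBSOTf/2,6-lutidine gives the silyl ether tert-butyl (3S,4S)-3-[(4S)-4-benzyl-2-oxo-1,3-oxazolidine-3-carbonyl]-4-[4-(benzyloxy)-3-methoxyphenyl]-4-[(tert-butyldimethylsilyl)oxy]butanoate F5. LiBH4/MeOH in THF at 0 °C removes the auxiliary, the tert-butyl ester being inert, to give tert-butyl (3R,4S)-4-[4-(benzyloxy)-3-methoxyphenyl]-4-[(tert-butyldimethylsilyl)oxy]-3-(hydroxymethyl)butanoate F6. KOt-Bu (catalytic) in THF then closes the lactone, and the sequence comes back to the route at 8.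

Step 4. The hydride may also reduce the methyl ester or the lactone product, or attack the endocyclic carbamate carbonyl of the hindered imide. The silyl group may also migrate from the benzylic to the primary oxygen under the basic conditions before lactonization. The fallback replaces the one-flask reduction by hydrolysis followed by a carboxyl-selective reduction. It sets out from 6, which is cleaved with LiOH/H2O2 in THF/H2O at 0 °C to (2S,3S)-3-[4-(benzyloxy)-3-methoxyphenyl]-3-[(tert-butyldimethylsilyl)oxy]-2-(2-methoxy-2-oxoethyl)propanoic acid F7. BH3·SMe2 in THF at 0 °C reduces only the free acid to give hydroxy ester 7, which is lactonized by warming in toluene with a trace of PPTS, and the sequence comes back to the route at 8.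

Further compounds
F1 | step 7 | (3R,4R)-3-[4-(benzyloxy)-3,5-dimethoxybenzyl]-4-{(S)-[4-(benzyloxy)-3-methoxyphenyl](hydroxy)methyl}oxolan-2-one | COc1cc(C[C@H]2C(=O)OC[C@@H]2[C@H](O)c2ccc(OCc3ccccc3)c(OC)c2)cc(OC)c1OCc1ccccc1
F2 | step 2 | 4-tert-butoxy-4-oxobutanoic pivalic anhydride | CC(C)(C)OC(=O)CCC(=O)OC(=O)C(C)(C)C
F3 | step 2 | tert-butyl 4-[(4S)-4-benzyl-2-oxo-1,3-oxazolidin-3-yl]-4-oxobutanoate | CC(C)(C)OC(=O)CCC(=O)N1[C@@H](Cc2ccccc2)COC1=O
F4 | step 2 | tert-butyl (3S,4S)-3-[(4S)-4-benzyl-2-oxo-1,3-oxazolidine-3-carbonyl]-4-[4-(benzyloxy)-3-methoxyphenyl]-4-hydroxybutanoate | CC(C)(C)OC(=O)C[C@H](C(=O)N1[C@@H](Cc2ccccc2)COC1=O)[C@H](O)c1ccc(OCc2ccccc2)c(OC)c1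
F5 | step 2 | tert-butyl (3S,4S)-3-[(4S)-4-benzyl-2-oxo-1,3-oxazolidine-3-carbonyl]-4-[4-(benzyloxy)-3-methoxyphenyl]-4-[(tert-butyldimethylsilyl)oxy]butanoate | CC(C)(C)OC(=O)C[C@H](C(=O)N1[C@@H](Cc2ccccc2)COC1=O)[C@H](O[Si](C)(C)C(C)(C)C)c1ccc(OCc2ccccc2)c(OC)c1
F6 | step 2 | tert-butyl (3R,4S)-4-[4-(benzyloxy)-3-methoxyphenyl]-4-[(tert-butyldimethylsilyl)oxy]-3-(hydroxymethyl)butanoate | CC(C)(C)OC(=O)C[C@H](CO)[C@H](O[Si](C)(C)C(C)(C)C)c1ccc(OCc2ccccc2)c(OC)c1
F7 | step 4 | (2S,3S)-3-[4-(benzyloxy)-3-methoxyphenyl]-3-[(tert-butyldimethylsilyl)oxy]-2-(2-methoxy-2-oxoethyl)propanoic acid | COC(=O)C[C@H](C(O)=O)[C@H](O[Si](C)(C)C(C)(C)C)c1ccc(OCc2ccccc2)c(OC)c1
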